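**Plan**
- Retrosynthesis: the methide carbon–aryl bond is cut first (aryllithium plus diaryl ketone), then ring A bonds C1–C2 and C5–C6 with the bridging oxygen put back (furan/ynone [4+2]), then the diyne sp–sp bond and the furan–aryl bond.
- Enabling feature: in ring A (central benzene; C1 bears the methide carbon, C2 the aryl, C3/C4 are CH, C5 the CH2OH, C6 the alkynyl) C2–C5 with their substituents are a 2-aryl-5-(oxymethyl)furan, and C1/C6 are the two carbons of the carbonyl-conjugated triple bond of a diynone.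
- Forward: furan 5 (3 steps) and diynone 12 (5 steps, both aryl halves from one aldehyde) are joined in a cycloaddition that closes the six-membered carbocycle as a 7-oxanorbornadiene; loss of the bridging oxygen gives ring A; aryllithium addition and global desilylation/dehydration give the quinone methide.
- Stereochemistry: the target has no stereocentre; the carbinol centre of 8/11 and the bridgeheads of 13 are racemic and are erased in steps 8 and 10.
- Protection: all phenols and the CH2OH travel as silyl ethers, so the endgame needs only buffered fluoride and weak acid.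

Key step: step 9

Assumption: the target SMILES carries no stereodescriptor and the molecule has no stereocentre (the two oxygenated rings on the methide carbon exchange roles by tautomerism), so the achiral constitution is the "single enantiomer"; no enantiocontrol is built in. TBS = tert-butyldimethylsilyl throughout.

**Step 1**
Reactants: 1 5-bromofuran-2-carbaldehyde; 2 4-hydroxyphenylboronic acid
Product: 3 5-(4-hydroxyphenyl)furan-2-carbaldehyde
Conditions: Pd(PPh3)4 (3 mol %), K2CO3, 1,4-dioxane/H2O, 85 °C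
Reagents that add atoms: none
Why: Suzuki–Miyaura coupling of an electron-poor 2-bromofuran, which tolerates the free phenol (present as phenoxide) and the aldehyde.

**Step 2**
Reactants: 3 5-(4-hydroxyphenyl)furan-2-carbaldehyde
Product: 4 4-[5-(hydroxymethyl)furan-2-yl]phenol
Conditions: NaBH4, MeOH, 0 °C; pH 7 work-up
Reagents that add atoms: none
Why: borohydride reduction of the aldehyde leaves furan and phenol untouched, and the neutral work-up protects the acid-labile arylfurfuryl alcohol, which is carried on crude.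

**Step 3**
Reactants: 4 4-[5-(hydroxymethyl)furan-2-yl]phenol
Product: 5 2-[4-(TBSO)phenyl]-5-[(TBSO)methyl]furan (both hydroxyls as TBS ethers)
Conditions: TBSCl (2.4 equiv), imidazole, DMF, 0 °C → rt
Reagents that add atoms: tert-butyldimethylsilyl chloride, CC(C)(C)[Si](C)(C)Cl
Why: imidazole-promoted silylation caps the phenol and the primary alcohol in one operation, giving an electron-rich furan without an ionisable ester at the furfuryl position.

**Step 4**
Reactants: 6 4-(TBSO)benzaldehyde; 7 ethynylmagnesium bromide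
Product: 8 rac-1-[4-(TBSO)phenyl]prop-2-yn-1-ol
Conditions: THF, 0 °C; then H2O
Reagents that add atoms: none
Why: Grignard 1,2-addition to the aldehyde; the carbinol centre forms without control (racemic) and is removed by oxidation in step 8.

**Step 5**
Reactants: 6 4-(TBSO)benzaldehyde
Product: 9 tert-butyl[4-(2,2-dibromoethenyl)phenoxy]dimethylsilane
Conditions: CBr4, PPh3, Zn, CH2Cl2, rt
Reagents that add atoms: carbon tetrabromide, BrC(Br)(Br)Br
Why: Ramirez dibromo-olefination (first stage of the Corey–Fuchs sequence) under neutral conditions that leave the aryl silyl ether intact.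

**Step 6**
Reactants: 9 tert-butyl[4-(2,2-dibromoethenyl)phenoxy]dimethylsilane
Product: 10 [4-(bromoethynyl)phenoxy](tert-butyl)dimethylsilane
Conditions: NaHMDS (1.05 equiv), THF, −78 °C
Reagents that add atoms: none
Why: E2 dehydrobromination of a 1,1-dibromoalkene by a hindered amide base stops at the 1-bromoalkyne, because this base does not undergo halogen–metal exchange.

**Step 7**
Reactants: 8 rac-1-[4-(TBSO)phenyl]prop-2-yn-1-ol; 10 [4-(bromoethynyl)phenoxy](tert-butyl)dimethylsilane
Product: 11 rac-1,5-bis[4-(TBSO)phenyl]penta-2,4-diyn-1-ol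
Conditions: CuCl (5 mol %), NH2OH·HCl (10 mol %), 30% aq. n-BuNH2, CH2Cl2, 0 °C
Reagents that add atoms: none
Why: Cadiot–Chodkiewicz coupling of a propargylic alcohol (copper acetylide) with a 1-bromoalkyne forms the unsymmetrical diyne, and the short, cold, biphasic protocol spares the aryl silyl ethers.

**Step 8**
Reactants: 11 rac-1,5-bis[4-(TBSO)phenyl]penta-2,4-diyn-1-ol
Product: 12 1,5-bis[4-(TBSO)phenyl]penta-2,4-diyn-1-one
Conditions: activated MnO2 (excess), CH2Cl2, rt
Reagents that add atoms: none
Why: MnO2 oxidation of a doubly activated (benzylic and propargylic) alcohol gives the diynone under neutral conditions and removes the racemic stereocentre.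

**Step 9**
Reactants: 5 2-[4-(TBSO)phenyl]-5-[(TBSO)methyl]furan; 12 1,5-bis[4-(TBSO)phenyl]penta-2,4-diyn-1-one
Product: 13 rac-{1-[4-(TBSO)phenyl]-4-[(TBSO)methyl]-3-{[4-(TBSO)phenyl]ethynyl}-7-oxabicyclo[2.2.1]hepta-2,5-dien-2-yl}[4-(TBSO)phenyl]methanone (oxygen bridge fixes the bridgeheads cis; one enantiomer drawn)
Conditions: Me2AlCl (1.1 equiv), CH2Cl2, −78 → −30 °C; cold pH 7 buffer
Reagents that add atoms: none
Why: Me2AlCl binds the ketone oxygen of 12 and lowers the LUMO of the carbonyl-conjugated C2≡C3, which accepts furan 5 as the 4π partner in a normal-demand, strongly asynchronous [4+2] cycloaddition; the closest known reaction type is the Lewis-acid-promoted Diels–Alder addition of furans to acetylenic carbonyl compounds giving 7-oxanorbornadienes. The six-membered carbocycle that becomes ring A is closed by this intermolecular cycloaddition, furan C5 (CH2OTBS) bonding to the ynone β-carbon C3 (ring A C5–C6) ahead of furan C2 (aryl) bonding to the α-carbon C2 (ring A C1–C2), with the furan oxygen left as the 1,4-bridge. The two bridgehead stereocentres arise together from the suprafacial addition and the bicyclic frame allows only the cis-bridged relative configuration; with no chiral element present 13 is racemic, which is immaterial because both centres are destroyed in step 10. The step needs regioselectivity (aroyl next to the aryl bridgehead, alkynyl next to the CH2OTBS bridgehead), secured by pairing the largest HOMO coefficient of the furan (the carbon remote from the donor aryl, whose attack leaves aryl-stabilised oxocarbenium character at the other terminus) with the largest LUMO coefficient of the complexed ynone (the β-carbon), and chemoselectivity for C2≡C3 over C4≡C5, secured because only the former is conjugated to the aluminium-bound carbonyl while the latter carries the donor aryl group. The 2,5-disubstitution of the furan blocks Friedel–Crafts-type alkenylation and the substituted bridgeheads block isomerisation to a phenol, so a cold neutral quench should deliver 13 intact.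

**Step 10**
Reactants: 13 rac-7-oxanorbornadienyl ketone
Product: 14 {4'-(TBSO)-4-[(TBSO)methyl]-3-{[4-(TBSO)phenyl]ethynyl}-[1,1'-biphenyl]-2-yl}[4-(TBSO)phenyl]methanone
Conditions: Fe2(CO)9 (1.5 equiv), toluene, 60 °C
Reagents that add atoms: none
Why: iron-carbonyl deoxygenation of a 7-oxanorbornadiene, in which an Fe(CO)4 fragment binds the strained bicycle, inserts into a bridgehead C–O bond and extrudes the oxygen with aromatisation as driving force, while ketone and silyl ethers are inert and the moderate temperature is meant to outpace complexation of the diarylalkyne.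

**Step 11**
Reactants: 14 biphenylyl aryl ketone; 15 (4-bromophenoxy)(tert-butyl)dimethylsilane
Product: 17 {4'-(TBSO)-4-[(TBSO)methyl]-3-{[4-(TBSO)phenyl]ethynyl}-[1,1'-biphenyl]-2-yl}bis[4-(TBSO)phenyl]methanol, via 4-(tert-butyldimethylsilyloxy)phenyllithium 16 (not isolated)
Conditions: 15 (2.0 equiv), n-BuLi (1.9 equiv), THF, −78 °C; then 14, −78 → −20 °C; H2O
Reagents that add atoms: none
Why: bromine–lithium exchange gives aryllithium 16, whose 1,2-addition is the only pathway open to the non-enolisable diaryl ketone (the slim alkynyl ortho substituent leaves one carbonyl face accessible), and the cold quench keeps the tertiary alkoxide from adding to the neighbouring alkyne; the new carbinol carbon bears two identical aryl groups and is not a stereocentre.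

**Step 12**
Reactants: 17 penta-TBS triarylcarbinol
Product: 19 selaginellin, via desilylated triarylcarbinol 18 (not isolated)
Conditions: TBAF (6 equiv), AcOH (6 equiv), THF, 0 °C → rt; then AcOH (excess), rt
Reagents that add atoms: none
Why: buffered fluoride cleaves all five Si–O bonds without leaving free alkoxide, and the resulting 4-hydroxyphenyl triarylcarbinol 18 loses water under weak acid through the p-hydroxy-stabilised trityl cation to give the quinone methide (fuchsone formation), the two p-hydroxyphenyl groups on the methide carbon being equivalent so that one product results.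

**Compound list**
1 | 5-bromofuran-2-carbaldehyde | O=Cc1ccc(Br)o1 | starting material
2 | 4-hydroxyphenylboronic acid | OB(O)c1ccc(O)cc1 | starting material
3 | 5-(4-hydroxyphenyl)furan-2-carbaldehyde | O=Cc1ccc(o1)-c1ccc(O)cc1 | intermediate
4 | 4-[5-(hydroxymethyl)furan-2-yl]phenol | OCc1ccc(o1)-c1ccc(O)cc1 | intermediate
5 | 2-[4-(TBSO)phenyl]-5-[(TBSO)methyl]furan | CC(C)(C)[Si](C)(C)OCc1ccc(o1)-c1ccc(O[Si](C)(C)C(C)(C)C)cc1 | intermediate
6 | 4-[(tert-butyldimethylsilyl)oxy]benzaldehyde | O=Cc1ccc(O[Si](C)(C)C(C)(C)C)cc1 | starting material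
7 | ethynylmagnesium bromide | C#C[Mg]Br | starting material
8 | rac-1-[4-(TBSO)phenyl]prop-2-yn-1-ol (racemic, one enantiomer drawn) | O[C@H](C#C)c1ccc(O[Si](C)(C)C(C)(C)C)cc1 | intermediate
9 | tert-butyl[4-(2,2-dibromoethenyl)phenoxy]dimethylsilane | BrC(Br)=Cc1ccc(O[Si](C)(C)C(C)(C)C)cc1 | intermediate
10 | [4-(bromoethynyl)phenoxy](tert-butyl)dimethylsilane | BrC#Cc1ccc(O[Si](C)(C)C(C)(C)C)cc1 | intermediate
11 | rac-1,5-bis[4-(TBSO)phenyl]penta-2,4-diyn-1-ol (racemic, one enantiomer drawn) | O[C@H](C#CC#Cc1ccc(O[Si](C)(C)C(C)(C)C)cc1)c1ccc(O[Si](C)(C)C(C)(C)C)cc1 | intermediate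
12 | 1,5-bis[4-(TBSO)phenyl]penta-2,4-diyn-1-one | O=C(C#CC#Cc1ccc(O[Si](C)(C)C(C)(C)C)cc1)c1ccc(O[Si](C)(C)C(C)(C)C)cc1 | intermediate
13 | rac-{1-[4-(TBSO)phenyl]-4-[(TBSO)methyl]-3-{[4-(TBSO)phenyl]ethynyl}-7-oxabicyclo[2.2.1]hepta-2,5-dien-2-yl}[4-(TBSO)phenyl]methanone (racemic, one enantiomer drawn) | CC(C)(C)[Si](C)(C)Oc1ccc(cc1)[C@@]23C=C[C@@](CO[Si](C)(C)C(C)(C)C)(O2)C(C#Cc2ccc(O[Si](C)(C)C(C)(C)C)cc2)=C3C(=O)c2ccc(O[Si](C)(C)C(C)(C)C)cc2 | intermediate
14 | {4'-(TBSO)-4-[(TBSO)methyl]-3-{[4-(TBSO)phenyl]ethynyl}-[1,1'-biphenyl]-2-yl}[4-(TBSO)phenyl]methanone | CC(C)(C)[Si](C)(C)OCc1ccc(-c2ccc(O[Si](C)(C)C(C)(C)C)cc2)c(C(=O)c2ccc(O[Si](C)(C)C(C)(C)C)cc2)c1C#Cc1ccc(O[Si](C)(C)C(C)(C)C)cc1 | intermediate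
15 | (4-bromophenoxy)(tert-butyl)dimethylsilane | Brc1ccc(O[Si](C)(C)C(C)(C)C)cc1 | starting material
16 | 4-(tert-butyldimethylsilyloxy)phenyllithium | [Li]c1ccc(O[Si](C)(C)C(C)(C)C)cc1 | intermediate
17 | {4'-(TBSO)-4-[(TBSO)methyl]-3-{[4-(TBSO)phenyl]ethynyl}-[1,1'-biphenyl]-2-yl}bis[4-(TBSO)phenyl]methanol | CC(C)(C)[Si](C)(C)OCc1ccc(-c2ccc(O[Si](C)(C)C(C)(C)C)cc2)c(C(O)(c2ccc(O[Si](C)(C)C(C)(C)C)cc2)c2ccc(O[Si](C)(C)C(C)(C)C)cc2)c1C#Cc1ccc(O[Si](C)(C)C(C)(C)C)cc1 | intermediate
18 | {4'-hydroxy-4-(hydroxymethyl)-3-[(4-hydroxyphenyl)ethynyl]-[1,1'-biphenyl]-2-yl}bis(4-hydroxyphenyl)methanol | OCc1ccc(-c2ccc(O)cc2)c(C(O)(c2ccc(O)cc2)c2ccc(O)cc2)c1C#Cc1ccc(O)cc1 | intermediate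
19 | selaginellin, 4-{[4'-hydroxy-4-(hydroxymethyl)-3-[(4-hydroxyphenyl)ethynyl]-[1,1'-biphenyl]-2-yl](4-hydroxyphenyl)methylidene}cyclohexa-2,5-dien-1-one | O=C1C=CC(=C(c2ccc(O)cc2)c2c(-c3ccc(O)cc3)ccc(CO)c2C#Cc2ccc(O)cc2)C=C1 | target

**Step count and risks**
Total steps: 12. Longest linear sequence: 8 (steps 5, 6, 7, 8, 9, 10, 11, 12, from aldehyde 6).

Steps most likely to fail:

1. Step 9. The β-substituted, singly activated ynone may add too slowly to the hindered, aryl-conjugated furan. The Lewis acid may open the oxygen bridge of the adduct or erode the regioselectivity. The fallback sets out from alkynol 8 and furan 5 and returns at ketone 14. Bromination of 8 (NBS, cat. AgNO3, acetone) should give rac-3-bromo-1-[4-(TBSO)phenyl]prop-2-yn-1-ol F1, and MnO2 oxidation 3-bromo-1-[4-(TBSO)phenyl]prop-2-yn-1-one F2. This smaller, more electrophilic haloynone should add to 5 in warm toluene without Lewis acid, its β-carbon again bonding to the CH2OTBS terminus, to give rac-{3-bromo-1-[4-(TBSO)phenyl]-4-[(TBSO)methyl]-7-oxabicyclo[2.2.1]hepta-2,5-dien-2-yl}[4-(TBSO)phenyl]methanone F3. Iron-carbonyl deoxygenation as in step 10 would give {3-bromo-4'-(TBSO)-4-[(TBSO)methyl]-[1,1'-biphenyl]-2-yl}[4-(TBSO)phenyl]methanone F4. Sonogashira coupling (Pd(PPh3)2Cl2, CuI, Et3N, THF, 60 °C) with tert-butyl(4-ethynylphenoxy)dimethylsilane F5, made from dibromoalkene 9 with n-BuLi (2.1 equiv, THF, −78 °C), then installs the arylethynyl group and rejoins the route at 14.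

2. Step 10. Iron carbonyl fragments may bind the diarylalkyne in competition with oxygen abstraction, or the extrusion may stall at an iron-bound intermediate. The fallback sets out from 13 and returns at 14 by a stepwise reductive opening. SmI2 (2.2 equiv, THF/MeOH, −78 °C) should reduce the enone by two electrons and expel the γ-oxygen, i.e. the bridge C–O bond at the CH2OTBS bridgehead. Protonation would give {6-hydroxy-6-[4-(TBSO)phenyl]-3-[(TBSO)methyl]-2-{[4-(TBSO)phenyl]ethynyl}cyclohexa-2,4-dien-1-yl}[4-(TBSO)phenyl]methanone F6 as a diastereomer mixture. Brief treatment with PPTS in CH2Cl2 should dehydrate this β-hydroxy ketone to the arene 14.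

3. Step 12. A benzylic alkoxide generated by fluoride may add to the neighbouring alkyne (5-exo-dig), or dehydration of the carbinol may remain incomplete in the basic medium. The fallback sets out from 17 and returns at 19 by staged deprotection. KHF2 in MeOH at rt should cleave only the four aryl silyl ethers, and an acetic acid work-up should then form the quinone methide with the primary silyl ether intact: 4-{[4-[(TBSO)methyl]-4'-hydroxy-3-[(4-hydroxyphenyl)ethynyl]-[1,1'-biphenyl]-2-yl](4-hydroxyphenyl)methylidene}cyclohexa-2,5-dien-1-one F7. AcOH/THF/H2O (3:1:1, rt) would then free the CH2OH without any base and give 19.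

**Further compounds**
F1 | step 9 | rac-3-bromo-1-[4-(TBSO)phenyl]prop-2-yn-1-ol (racemic, one enantiomer drawn) | O[C@H](C#CBr)c1ccc(O[Si](C)(C)C(C)(C)C)cc1
F2 | step 9 | 3-bromo-1-[4-(TBSO)phenyl]prop-2-yn-1-one | O=C(C#CBr)c1ccc(O[Si](C)(C)C(C)(C)C)cc1
F3 | step 9 | rac-{3-bromo-1-[4-(TBSO)phenyl]-4-[(TBSO)methyl]-7-oxabicyclo[2.2.1]hepta-2,5-dien-2-yl}[4-(TBSO)phenyl]methanone (racemic, one enantiomer drawn) | CC(C)(C)[Si](C)(C)Oc1ccc(cc1)[C@@]23C=C[C@@](CO[Si](C)(C)C(C)(C)C)(O2)C(Br)=C3C(=O)c2ccc(O[Si](C)(C)C(C)(C)C)cc2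
F4 | step 9 | {3-bromo-4'-(TBSO)-4-[(TBSO)methyl]-[1,1'-biphenyl]-2-yl}[4-(TBSO)phenyl]methanone | CC(C)(C)[Si](C)(C)OCc1ccc(-c2ccc(O[Si](C)(C)C(C)(C)C)cc2)c(C(=O)c2ccc(O[Si](C)(C)C(C)(C)C)cc2)c1Br
F5 | step 9 | tert-butyl(4-ethynylphenoxy)dimethylsilane | C#Cc1ccc(O[Si](C)(C)C(C)(C)C)cc1
F6 | step 10 | {6-hydroxy-6-[4-(TBSO)phenyl]-3-[(TBSO)methyl]-2-{[4-(TBSO)phenyl]ethynyl}cyclohexa-2,4-dien-1-yl}[4-(TBSO)phenyl]methanone (racemic diastereomer mixture) | O=C(c1ccc(O[Si](C)(C)C(C)(C)C)cc1)C1C(C#Cc2ccc(O[Si](C)(C)C(C)(C)C)cc2)=C(CO[Si](C)(C)C(C)(C)C)C=CC1(O)c1ccc(O[Si](C)(C)C(C)(C)C)cc1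
F7 | step 12 | 4-{[4-[(TBSO)methyl]-4'-hydroxy-3-[(4-hydroxyphenyl)ethynyl]-[1,1'-biphenyl]-2-yl](4-hydroxyphenyl)methylidene}cyclohexa-2,5-dien-1-one | CC(C)(C)[Si](C)(C)OCc1ccc(-c2ccc(O)cc2)c(C(=C2C=CC(=O)C=C2)c2ccc(O)cc2)c1C#Cc1ccc(O)cc1
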